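## The problem

Atoms are numbered C1 (senecioate carbinol), C2, C3 (isovalerate carbinol), C4 (CMe2), C5, C6, C7 (C=O), C8, C9 (C–CH3), C10 and C11 (quaternary C–CH3), with ring bonds C1–C11, C5–C10 and C6–C11. The target is a longipinane-type diester in which a cyclobutane (C5–C6–C11–C10) is spanned across C6/C10 by the enone bridge C7(=O)–C8=C9(CH3) and, on the opposite face, across C5/C11 by the chain C4–C3–C2–C1, so that the seven-membered ring is flanked by the quaternary carbons C4 and C11. The four cyclobutane stereocentres are locked to one another, because with the two bridges on opposite faces only one relative arrangement exists, and only its absolute sense has to be set. The carbinol centres C1 (R) and C3 (R) are trans, and since the skeleton is almost mirror-symmetric about the plane through C5, C11 and the four-carbon bridge (the halves differ only in C7=O versus C9–CH3), the ring cannot distinguish the two faces of C1: a reagent must tie C1 to the sense of the enone bridge, after which a second reagent can set C3. The two esters differ and sit on hindered neopentyl-type alcohols, and the conjugated senecioate does not survive hydride, organometallics or singlet oxygen, so the order of acylation is dictated by the chemistry that lies between them. The cyclobutane is strained, and a cation or radical on a carbon attached to it (for example the C11 methyl carbon) would open or expand the ring, so such carbons must be handled by ionic SN2 chemistry. The enabling feature is that C5 and C11 are 1,3-related cyclobutane atoms carrying the two ends of the four-carbon bridge: a bond between them makes a bicyclo[1.1.0]butane whose wing carbons C6/C10 are already tied by C7–C9. A 1,3-dioxygenated four-carbon diene can then be inserted into that C5–C11 σ bond, forming C4–C5 and C1–C11 together.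

## Retrosynthesis

Esters last (30 ⇐ 29 ⇐ 28; 24 ⇐ 23). The two acyl C–O bonds are cut first. The senecioate of 30 is put on alcohol 29 in the final step because it tolerates none of the earlier reagents, and 29 comes from silyl ether 28. The saturated isovalerate is placed on O3 of alcohol 23, giving 24, as soon as hydride chemistry is over. O1 stays a silyl ether in between, so the two hydroxyls are told apart by the order in which they appear and not by selective acylation of a diol. The forward steps are plain acylations of hindered secondary alcohols.

Enone bridge (28 ⇐ 27 ⇐ 26 ⇐ 24). The C9–CH3 bond is cut to enone 26 (conjugate methylation to silyl enol ether 27, then Saegusa–Ito dehydrogenation). The C7 carbonyl is traced to the plain C7=C8 alkene of 24 by a singlet-oxygen ene reaction with allylic transposition. Carrying the methyl on the bridge from the start was rejected: dibromocarbene would add to the methyl-substituted analogue of diene 1 at the wrong (trisubstituted) alkene, and the following C–H insertion would have two non-equivalent allylic methylenes to choose from. The symmetric diene avoids both problems at the price of three late steps, which must leave the isovalerate and the silyl ether untouched.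

Seven-membered ring substituents (23 ⇐ 22 ⇐ 21 ⇐ 20 ⇐ 19 ⇐ 18 ⇐ 16 ⇐ 14). The C11 methyl of 23 is the reduced form of an ester (20 → 21 → 22 → 23). The ester is needed as the acceptor of the key step and is reduced only when no ketone is left. The C3–H bond of 20 comes from ketone 19 by Corey–Bakshi–Shibata reduction (quaternary C4 against C2H2). The C1–O bond of 18, silylated to 19, comes from enone 16 by catalyst-controlled conjugate borylation and oxidation. The two C4–CH3 bonds of 16 come from enone 14 by double enolate methylation. Enone 14 thus carries no stereocentre in the seven-membered ring, so nothing uncontrolled is made in the key step; the forward steps ask for two reagent-controlled additions on a ring that offers no bias of its own.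

Key cut (14 ⇐ 13 ⇐ 10 + 11). C4–C5 and C1–C11 are cut together, which leaves the tricyclic bicyclobutane 10 and the commercial diene 11, (E)-1-methoxy-3-(trimethylsilyloxy)buta-1,3-diene. Cutting only one of these bonds would need a cyclobutane that already carries a quaternary-flanked side chain; cutting both reduces the problem to a seven-carbon hydrocarbon. Three design choices follow from what the forward reaction requires. The acceptor on C11 is an ester, and a menthyl ester is used so that the same group also serves for resolution. C5 carries a phenylseleno donor: nucleophiles open simple bicyclobutanes from the rear of the central bond, which here lies under the C7–C9 bridge and cannot lead to a ring, whereas the donor turns C5 into a planar seleno-carbenium centre that can be attacked on the open convex face; selenium is removed in the next step (13 → 14). The nucleophilic diene terminus is CH2 and not CMe2, because joining two fully substituted carbons at this stage is too crowded; the methyls follow in step 7.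

Bicyclobutane (10 ⇐ 8 ⇐ 5 ⇐ 3 ⇐ 1 + 2, with 6). The C5–Se bond of 10 is cut to ester 8 (bridgehead metalation and selenenylation). The C11–CO bond of 8 is cut to hydrocarbon 5 and (−)-menthyl chloroformate 6 (bridgehead lithiation and acylation). The two bridgeheads of 5 are enantiotopic, so the acylation gives two diastereomeric esters, and isolating 8 from this pair fixes the absolute configuration. Hydrocarbon 5 is the carbenoid C–H insertion product of dibromide 3, made from cyclohexa-1,4-diene 1 and bromoform 2; symmetry makes both steps regiochemically unambiguous.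

## Roads not taken

Alternative 1: cut C1–C11 only. Precursor A1 holds the finished enone bridge, an exocyclic methylene on C11 and a CMe2–CO–CH=CH–O-(4-methoxybenzyl) chain on C5. Fe(acac)3/PhSiH3 would transfer a hydrogen atom to the methylene; the tertiary C11 radical adds to C1 of the β-alkoxy enone and closes the seven-membered ring to A2. The key step belongs to a well-established reaction class, the enone bridge and C9 methyl are present from the start, and C1–O arrives in the cyclisation; in precedent and in the endgame this road is better than the chosen one. Its weak points are these: A1 already contains the cyclobutane with both crowded appendages, and this plan says nothing about how to make it. The seven-membered closure onto a donor-substituted acceptor competes with simple reduction of the radical, the bridge enone is a second radical acceptor, and C1 is formed under the same near-mirror symmetry with no reagent to control it. Against this, the chosen plan offers three steps to the cyclobutane core, both ring bonds in one operation, and a catalyst-set C1.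

Alternative 2: cut C9–C10 and C6–C7, building the enone ring onto a cyclobutanone. The enamine of cyclobutanone ester A3 with pyrrolidine A4 would react with acid chloride A5 by addition–elimination at one α-carbon and acylation at the other, giving bicyclic diketo ester A6. This is by far the shortest entry to the verbenone-like half, with the C11 methyl, the C7 enone and the C9 methyl all in place; the chosen route spends six steps on these features. The weak points: 2-acylcyclobutanones open readily, the bridging closure must form a strained bicyclo[3.1.1] system, and discrimination of the enantiotopic α-carbons by A4 is uncertain. A6 also still lacks the whole seven-membered ring: C5 is a ketone that must become CH–C4 with C4 quaternary and with facial control. The chosen plan makes exactly those two hard bonds (C4–C5, C1–C11) in its key step.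

Alternative 3: cut C7–C8. In aldehyde A7, Me2AlCl would promote a carbonyl-ene reaction between the C7 aldehyde on C6 and the isopropenyl group on C10, while the C6 epimers equilibrate through the enol; the product is homoallylic alcohol A8. The ring closure comes late, with both oxygen substituents already differentiated and the C9 methyl supplied by the isopropenyl group; the dynamic epimerisation is forgiving, and the endgame is shorter than the chosen one. The weak points: A7 is a bicyclo[4.1.1]octane with four contiguous cyclobutane stereocentres, and its synthesis is the real problem. The ene closure forms a strained ring through a cation-like transition state next to a cyclobutane, so Prins or ring-expansion pathways threaten, and enolisation of a hindered cyclobutanecarbaldehyde under a Lewis acid is not assured. The chosen plan addresses the cyclobutane and both flanking bonds directly and pays for it with a longer endgame.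

Key step: step 5

Remark (assumption): ester 8 and its diastereomer (ester on the other bridgehead, same menthyl group) are taken to be separable by chromatography or crystallisation; the bridgehead that carries the ester in 8 is to be confirmed by X-ray analysis.

## Steps

Step 1
Reactants: 1 cyclohexa-1,4-diene; 2 bromoform
Product: 3 7,7-dibromobicyclo[4.1.0]hept-3-ene (cis-fused)
Conditions: KOtBu, pentane, −20 → 0 °C (1 in excess)
Reagents that add atoms: none
Why: Dibromocarbene from bromoform and base adds once to the symmetric diene (gem-dihalocyclopropanation); excess diene suppresses the bis-adduct and the cis ring fusion is inherent.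

Step 2
Reactants: 3 7,7-dibromobicyclo[4.1.0]hept-3-ene
Product: 5 tricyclo[4.1.0.0(2,7)]hept-3-ene, via lithium carbenoid 4 (not isolated)
Conditions: MeLi, Et2O, −78 → 0 °C
Reagents that add atoms: none
Why: Bromine–lithium exchange gives the cyclopropylidene carbenoid, which inserts into the neighbouring allylic C–H bond (1,3-insertion) to form the bicyclobutane; the two allylic methylenes of 3 are equivalent by symmetry, so only one tricycle can form.

Step 3
Reactants: 5 tricyclo[4.1.0.0(2,7)]hept-3-ene; 6 (1R,2S,5R)-menthyl chloroformate
Product: 8 (1R,2S,5R)-menthyl tricyclo[4.1.0.0(2,7)]hept-3-ene-1-carboxylate (ester on the bridgehead that is C11 when the double bond is C7=C8 on the C6 wing), via 1-lithiotricycloheptene 7 (not isolated)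
Conditions: n-BuLi, TMEDA, Et2O, 0 °C → rt; then added to 6, THF, −78 °C; chromatographic separation of the two diastereomeric esters
Reagents that add atoms: none
Why: The bridgehead C–H bonds of a bicyclobutane are the most acidic in 5 and are lithiated directly; acylation occurs with retention. The bridgeheads are enantiotopic, so 8 and the diastereomer with the ester on the other bridgehead should form in equal amounts, and isolating 8 fixes the absolute configuration.

Step 4
Reactants: 8 menthyl tricycloheptene carboxylate
Product: 10 (1R,2S,5R)-menthyl 7-(phenylselanyl)tricyclo[4.1.0.0(2,7)]hept-3-ene-1-carboxylate (SePh on C5; ester on C11), via bridgehead lithio ester 9 (not isolated)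
Conditions: LiTMP (lithium 2,2,6,6-tetramethylpiperidide), THF, −78 °C; then PhSeCl, −78 °C; used at once
Reagents that add atoms: benzeneselenenyl chloride, Cl[Se]c1ccccc1
Why: Directed bridgehead metalation of an acceptor-substituted bicyclobutane: the remaining bridgehead hydrogen is acidified by the ester across the central bond, the ester has no α-hydrogen and is shielded by the menthyl group, and the anion is trapped with retention by the selenium electrophile.

Step 5
Reactants: 10 seleno bicyclobutane ester; 11 (E)-1-methoxy-3-(trimethylsilyloxy)buta-1,3-diene
Product: 13 tricyclic seleno enone (C11 menthyl ester; C5 SePh; C1=C2–C3(=O)–C4H2 in the new seven-membered ring; C7=C8; SePh and ester syn to the C7–C9 bridge), via silyl enol ether cycloadduct 12 (not isolated)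
Conditions: Sc(OTf)3 (10 mol%), 11 (2 equiv), CH2Cl2, −40 → 0 °C; then CF3CO2H, 0 °C
Reagents that add atoms: none
Why: Proposed new method: Sc(OTf)3 binds the ester carbonyl of 10 and, assisted by the selenium lone pair, the strained C5–C11 bond ionises to a seleno-stabilised cyclobutyl cation at C5 and a scandium ester enolate at C11; the CH2 terminus C4 of 11 adds to C5, the enolate closes on C1 of the resulting β-methoxy enone (intramolecular Mukaiyama–Michael addition) to give 12, and acid then removes the silyl group and methanol to leave enone 13. The closest known reaction type is the Lewis-acid-catalysed formal (4+3) cycloaddition of donor–acceptor acyl bicyclo[1.1.0]butanes with silyl dienol ethers to bicyclo[4.1.1]octanes, together with the alkylation of selenium-stabilised carbenium ions by silyl enol ethers. The seven-membered ring closes by a 7-endo-trig conjugate addition of an exocyclic enolate, helped by C4 and the enolate carbon being held 1,3-diaxial on the cyclobutane. C5 and C11 are the only new stereocentres and are set by topology: the concave face of the bicyclobutane is filled by the C7–C9 bridge, so a ring can form only when both new bonds lie on the convex face, which leaves SePh and the ester syn to that bridge. The selectivity the step needs is facial at C5, and this is what the selenium secures: a simple bicyclobutane is opened by nucleophiles from the rear of the central bond with inversion, which here would place C4 under the bridge and end in an open-chain adduct, whereas a planar seleno-carbenium ion can be attacked on its open convex face. Regiochemistry follows the donor–acceptor polarisation (nucleophilic C4 to C5, electrophilic C1 to C11), and C1 ceases to be a stereocentre on elimination, so no diastereomers arise.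

Step 6
Reactants: 13 tricyclic seleno enone
Product: 14 tricyclic enone ester (C5–H; otherwise as 13)
Conditions: Bu3SnH, azobisisobutyronitrile (cat.), benzene, 80 °C
Reagents that add atoms: none
Why: Radical chain deselenation; C5 is a ring-fusion atom, so hydrogen can only enter on the bridge side, and the bridgehead-type cyclobutyl radical is not aligned for ring opening. Enone, ester and alkene are inert under these conditions.

Step 7
Reactants: 14 tricyclic enone ester
Product: 16 C4 gem-dimethyl enone ester, via monomethyl ketone 15 (not isolated)
Conditions: LiN(iPr)2, THF, −78 °C, MeI; then LiN(iPr)2, MeI, DMPU, −78 → 0 °C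
Reagents that add atoms: iodomethane, CI
Why: Kinetic α′-enolate alkylation performed twice; C4 is the only enolisable position (C11 is quaternary, so no γ-deprotonation) and the ester has no α-hydrogen.

Step 8
Reactants: 16 C4 gem-dimethyl enone ester
Product: 18 (1R)-β-hydroxy ketone (C1–OH on the face toward C6; C3 ketone), via C1 pinacolboronate 17 (not isolated)
Conditions: CuCl (5 mol%), NaOtBu (10 mol%), (R,R)-2,3-bis(tert-butylmethylphosphino)quinoxaline (QuinoxP*; antipode chosen on a model enone for Re-face delivery), B2pin2, MeOH, THF, rt; then 30% H2O2, pH 7 buffer, 0 °C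
Reagents that add atoms: hydrogen peroxide, OO; bis(pinacolato)diboron, CC1(C)OB(OC1(C)C)B2OC(C)(C)C(C)(C)O2 (boron of 17 only)
Why: Copper-catalysed asymmetric conjugate borylation; the enone is nearly mirror-symmetric about its own plane (only the remote bridge and the menthyl group break it), so the chiral ligand decides and boron is delivered to the Re face of C1. C–B oxidation proceeds with retention to the (1R)-alcohol.

Step 9
Reactants: 18 β-hydroxy ketone
Product: 19 C1 tert-butyldimethylsilyl ether
Conditions: tBuMe2SiOTf, 2,6-lutidine, CH2Cl2, −78 → 0 °C
Reagents that add atoms: tert-butyldimethylsilyl triflate, CC(C)(C)[Si](C)(C)OS(=O)(=O)C(F)(F)F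
Why: Silylation of a hindered alcohol with the reactive triflate and a non-nucleophilic base; low temperature avoids β-elimination and no stereocentre is touched.

Step 10
Reactants: 19 silyloxy ketone
Product: 20 (1R,3R) C3 alcohol (O3 trans to O1; on the face toward C10)
Conditions: (S)-1-methyl-3,3-diphenyltetrahydro-1H,3H-pyrrolo[1,2-c][1,3,2]oxazaborole ((S)-Me-CBS, 20 mol%), catecholborane, toluene, −78 °C
Reagents that add atoms: none
Why: Corey–Bakshi–Shibata reduction; the ketone lies between quaternary C4 (large) and C2H2 (small), so the (S)-catalyst should give the (3R)-alcohol by reagent control. Catecholborane at low temperature spares the alkene and the ester.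

Step 11
Reactants: 20 hydroxy ester
Product: 21 diol (C11–CH2OH; C3–OH)
Conditions: LiAlH4, THF, 0 → 40 °C
Reagents that add atoms: none
Why: Hydride reduction of the hindered ester to the neopentyl alcohol with release of menthol; silyl ether and alkene are inert and no ketone is present at this stage.

Step 12
Reactants: 21 diol
Product: 22 primary tosylate
Conditions: TsCl, pyridine, 4-(dimethylamino)pyridine (cat.), CH2Cl2, 0 °C → rt
Reagents that add atoms: 4-methylbenzenesulfonyl chloride, Cc1ccc(cc1)S(Cl)(=O)=O
Why: Selective sulfonylation of the primary alcohol; the secondary C3 hydroxyl is shielded by the adjacent CMe2.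

Step 13
Reactants: 22 primary tosylate
Product: 23 C11 methyl compound (C1–OSi; C3–OH; C7=C8)
Conditions: LiEt3BH, THF, 0 → 65 °C
Reagents that add atoms: none
Why: SN2 hydride displacement of a neopentyl sulfonate by the most nucleophilic borohydride; a purely ionic SN2 path avoids the cyclobutylcarbinyl cation or radical that would open or expand the four-membered ring.

Step 14
Reactants: 23 C11 methyl alcohol
Product: 24 O3 isovalerate
Conditions: 3-methylbutanoyl chloride, pyridine, 4-(dimethylamino)pyridine, CH2Cl2, rt → 40 °C
Reagents that add atoms: 3-methylbutanoyl chloride, CC(C)CC(Cl)=O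
Why: Nucleophile-catalysed acylation of the only free hydroxyl.

Step 15
Reactants: 24 O3 isovalerate
Product: 26 bridge enone (C7=O; C8=C9), via allylic hydroperoxide 25 (not isolated)
Conditions: O2, 5,10,15,20-tetraphenylporphyrin (cat.), visible light, CH2Cl2, 0 °C; then Ac2O, pyridine, 4-(dimethylamino)pyridine, 0 °C → rt
Reagents that add atoms: oxygen, O=O
Why: Schenck ene reaction: singlet oxygen bonds to C7 and takes an allylic hydrogen from C9, moving the double bond to C8=C9 (abstraction from C6 would give a bridgehead alkene and is excluded); Kornblum–DeLaMare dehydration of the secondary hydroperoxide gives the enone. Nothing else in 24 reacts with singlet oxygen.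

Step 16
Reactants: 26 bridge enone
Product: 27 trimethylsilyl enol ether (C7(OSiMe3)=C8; C9 methyl on the face toward C5)
Conditions: Me2CuLi, Me3SiCl, THF, −78 °C
Reagents that add atoms: lithium dimethylcuprate, [Li+].C[Cu-]C; chlorotrimethylsilane, C[Si](C)(C)Cl
Why: Silyl-accelerated cuprate conjugate addition to a cyclic enone; methyl enters C9 anti to the C11 methyl group, the ester is tolerated at −78 °C, and this stereocentre is removed in step 17.

Step 17
Reactants: 27 silyl enol ether
Product: 28 β-methyl enone (C7=O; C8=C9(CH3))
Conditions: Pd(OAc)2 (1.1 equiv), MeCN, rt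
Reagents that add atoms: none
Why: Saegusa–Ito oxidation; the palladium enolate at C8 can eliminate β-hydride only from C9, giving the conjugated β-methyl enone regiospecifically.

Step 18
Reactants: 28 silyl ether enone
Product: 29 C1 alcohol
Conditions: HF·pyridine, THF/pyridine, 0 °C → rt
Reagents that add atoms: none
Why: Acidic fluoride cleaves the silyl ether without base, avoiding 1,3-migration of the isovalerate and β-elimination.

Step 19
Reactants: 29 C1 alcohol
Product: 30 CNP0335239.1
Conditions: 3-methylbut-2-enoyl chloride, pyridine, 4-(dimethylamino)pyridine (cat.), CH2Cl2, 0 °C → rt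
Reagents that add atoms: 3-methylbut-2-enoyl chloride, CC(C)=CC(Cl)=O
Why: Acylation of the last free hydroxyl; the weak base limits deconjugation of the senecioyl group through its vinylketene.

## Compound list

1 | cyclohexa-1,4-diene | C1=CCC=CC1 | starting material
2 | bromoform | BrC(Br)Br | starting material
3 | 7,7-dibromobicyclo[4.1.0]hept-3-ene (cis-fused, meso) | BrC1(Br)[C@H]2CC=CC[C@@H]12 | intermediate
4 | 7-bromo-7-lithiobicyclo[4.1.0]hept-3-ene (lithium carbenoid; not isolated) | [Li]C1(Br)[C@H]2CC=CC[C@@H]12 | intermediate
5 | tricyclo[4.1.0.0(2,7)]hept-3-ene (achiral; bridgeheads C5/C11, wings C6/C10, bridge C7=C8–C9H2) | [C@H]12[C@@H]3C=CC[C@H]1[C@H]23 | intermediate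
6 | (1R,2S,5R)-menthyl chloroformate | ClC(=O)O[C@@H]1C[C@H](C)CC[C@H]1C(C)C | starting material
7 | 1-lithiotricyclo[4.1.0.0(2,7)]hept-3-ene (racemic; enantiomer leading to 8 drawn; not isolated) | [Li][C@]12[C@@H]3C=CC[C@H]1[C@H]23 | intermediate
8 | (1R,2S,5R)-menthyl tricyclo[4.1.0.0(2,7)]hept-3-ene-1-carboxylate, diastereomer with the ester on C11 and the double bond C7=C8 on the C6 wing | O=C(O[C@@H]1C[C@H](C)CC[C@H]1C(C)C)[C@]23[C@@H]4C=CC[C@H]2[C@H]34 | intermediate
9 | 7-lithio derivative of 8 (lithium on C5; not isolated) | O=C(O[C@@H]1C[C@H](C)CC[C@H]1C(C)C)[C@]23[C@@H]4C=CC[C@H]2[C@]34[Li] | intermediate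
10 | (1R,2S,5R)-menthyl 7-(phenylselanyl)tricyclo[4.1.0.0(2,7)]hept-3-ene-1-carboxylate (SePh on C5, ester on C11) | O=C(O[C@@H]1C[C@H](C)CC[C@H]1C(C)C)[C@]23[C@@H]4C=CC[C@H]2[C@]34[Se]c5ccccc5 | intermediate
11 | (E)-1-methoxy-3-(trimethylsilyloxy)buta-1,3-diene | CO/C=C/C(=C)O[Si](C)(C)C | starting material
12 | cycloadduct: C1 methoxy (both C1 epimers), C2=C3 trimethylsilyl enol ether, C5 SePh, C11 menthyl ester (not isolated) | COC1C=C(O[Si](C)(C)C)C[C@]2([Se]c3ccccc3)[C@H]4C=CC[C@@H]2[C@]41C(=O)O[C@@H]5C[C@H](C)CC[C@H]5C(C)C | intermediate
13 | tricyclic seleno enone: C1=C2–C3(=O)–C4H2, C5 SePh and C11 menthyl ester syn to the C7–C9 bridge, C7=C8 | C1=CC(=O)C[C@]2([Se]c3ccccc3)[C@H]4C=CC[C@@H]2[C@]41C(=O)O[C@@H]5C[C@H](C)CC[C@H]5C(C)C | intermediate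
14 | tricyclic enone ester: as 13 with C5–H | C1=CC(=O)C[C@@H]2[C@H]3C=CC[C@@H]2[C@]31C(=O)O[C@@H]4C[C@H](C)CC[C@H]4C(C)C | intermediate
15 | 4-monomethyl enone ester (C4 epimers; not isolated) | C1=CC(=O)C(C)[C@@H]2[C@H]3C=CC[C@@H]2[C@]31C(=O)O[C@@H]4C[C@H](C)CC[C@H]4C(C)C | intermediate
16 | C4 gem-dimethyl enone ester | C1=CC(=O)C(C)(C)[C@@H]2[C@H]3C=CC[C@@H]2[C@]31C(=O)O[C@@H]4C[C@H](C)CC[C@H]4C(C)C | intermediate
17 | C1 pinacolboronate of the C3 ketone (boron on the face later taken by O1; not isolated) | CC1(C)OB(OC1(C)C)[C@@H]5CC(=O)C(C)(C)[C@@H]2[C@H]3C=CC[C@@H]2[C@]35C(=O)O[C@@H]4C[C@H](C)CC[C@H]4C(C)C | intermediate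
18 | (1R)-1-hydroxy-3-ketone, C11 menthyl ester | O[C@@H]1CC(=O)C(C)(C)[C@@H]2[C@H]3C=CC[C@@H]2[C@]31C(=O)O[C@@H]4C[C@H](C)CC[C@H]4C(C)C | intermediate
19 | (1R)-1-(tert-butyldimethylsilyloxy)-3-ketone, C11 menthyl ester | CC(C)(C)[Si](C)(C)O[C@@H]1CC(=O)C(C)(C)[C@@H]2[C@H]3C=CC[C@@H]2[C@]31C(=O)O[C@@H]4C[C@H](C)CC[C@H]4C(C)C | intermediate
20 | (1R,3R)-1-silyloxy-3-ol, C11 menthyl ester | CC(C)(C)[Si](C)(C)O[C@@H]1C[C@@H](O)C(C)(C)[C@@H]2[C@H]3C=CC[C@@H]2[C@]31C(=O)O[C@@H]4C[C@H](C)CC[C@H]4C(C)C | intermediate
21 | (1R,3R)-1-silyloxy-3-ol with C11 hydroxymethyl | CC(C)(C)[Si](C)(C)O[C@@H]1C[C@@H](O)C(C)(C)[C@@H]2[C@H]3C=CC[C@@H]2[C@]31CO | intermediate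
22 | primary tosylate of 21 | CC(C)(C)[Si](C)(C)O[C@@H]1C[C@@H](O)C(C)(C)[C@@H]2[C@H]3C=CC[C@@H]2[C@]31COS(=O)(=O)c4ccc(C)cc4 | intermediate
23 | (1R,3R)-1-silyloxy-3-ol with C11 methyl, C7=C8 | CC(C)(C)[Si](C)(C)O[C@@H]1C[C@@H](O)C(C)(C)[C@@H]2[C@H]3C=CC[C@@H]2[C@]31C | intermediate
24 | O3 isovalerate of 23 | CC(C)(C)[Si](C)(C)O[C@@H]1C[C@@H](OC(=O)CC(C)C)C(C)(C)[C@@H]2[C@H]3C=CC[C@@H]2[C@]31C | intermediate
25 | C7 hydroperoxide with C8=C9 (C7 configuration of no consequence; not isolated) | CC(C)(C)[Si](C)(C)O[C@@H]1C[C@@H](OC(=O)CC(C)C)C(C)(C)[C@@H]2[C@H]3C(OO)C=C[C@@H]2[C@]31C | intermediate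
26 | bridge enone: C7=O, C8=C9 (no C9 methyl) | CC(C)(C)[Si](C)(C)O[C@@H]1C[C@@H](OC(=O)CC(C)C)C(C)(C)[C@@H]2[C@H]3C(=O)C=C[C@@H]2[C@]31C | intermediate
27 | C7 trimethylsilyl enol ether with C9 methyl on the face toward C5 | CC(C)(C)[Si](C)(C)O[C@@H]1C[C@@H](OC(=O)CC(C)C)C(C)(C)[C@@H]2[C@H]3C(O[Si](C)(C)C)=C[C@@H](C)[C@@H]2[C@]31C | intermediate
28 | O1 silyl ether, O3 isovalerate, C7=O, C8=C9(CH3) | CC(C)(C)[Si](C)(C)O[C@@H]1C[C@@H](OC(=O)CC(C)C)C(C)(C)[C@@H]2[C@H]3C(=O)C=C(C)[C@@H]2[C@]31C | intermediate
29 | C1 alcohol, O3 isovalerate, enone bridge | O[C@@H]1C[C@@H](OC(=O)CC(C)C)C(C)(C)[C@@H]2[C@H]3C(=O)C=C(C)[C@@H]2[C@]31C | intermediate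
30 | CNP0335239.1 | CC(C)=CC(=O)O[C@@H]1C[C@@H](OC(=O)CC(C)C)C(C)(C)[C@@H]2[C@H]3C(=O)C=C(C)[C@@H]2[C@]31C | target

## Step count and least certain steps

Total: 19 steps. Longest linear sequence: 19 steps, from 1 to 30.

Step 5 (key step, Proposed new method). The most likely failure is attack of the diene on C5 from the rear of the still-intact central bond, under the C7–C9 bridge, if ionisation to the seleno-carbenium ion is not complete; the process then stops at an open-chain Michael-type adduct. A second risk is silyl transfer to the enolate before ring closure. The fallback sets out from 10 and comes back at 13, and it removes the strained bond before any C–C bond is made. Methanol is added across the central bond of 10 (catalytic camphorsulfonic acid, MeOH/CH2Cl2, −20 °C) to give the O,Se-acetal ester F1. The ester is converted to its silyl ketene acetal F2 (LiN(iPr)2, Me3SiCl, THF, −78 °C). Me3SiOTf then ionises the acetal to the free seleno-carbenium ion, which has no rear-side bias; it is alkylated by 11 on the face away from the bridge, and the ketene acetal closes on C1 (Mukaiyama–Michael) to 12 and, after CF3CO2H, 13.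

Step 4. The most likely failure is incomplete or unselective metalation next to the ester, or decomposition of the donor–acceptor bicyclobutane by premature heterolysis on handling. The fallback sets out from 5 and comes back at 14, and it introduces sulfur on the hydrocarbon first. 5 is lithiated (n-BuLi) and quenched with PhSSPh to give sulfide F3. A second bridgehead lithiation (n-BuLi, TMEDA) and acylation with 6 give, after separation of diastereomers, the more robust thio ester F4. The conditions of step 5 convert F4 into thio enone F5, and Bu3SnH with azobisisobutyronitrile in toluene at 110 °C removes sulfur to give 14.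

Step 3. The most likely failure is poor separation of 8 from its bridgehead diastereomer, which would erode the enantiomeric purity of everything downstream. The fallback sets out from 5 and comes back at 8. Lithio compound 7 is quenched with CO2, and the racemic acid is resolved by crystallisation: the required enantiomer, acid F6, is collected as its 1-phenylethylammonium salt F7 (amine antipode chosen so that the required acid gives the less soluble salt). Acid F6 is liberated from the salt with dilute HCl and esterified with (−)-menthol (dicyclohexylcarbodiimide, 4-(dimethylamino)pyridine) to give 8.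

Step 8. The most likely failure is slow boryl transfer to a β-carbon next to the quaternary C11, or insufficient facial control, with the menthyl ester working against the ligand. The fallback sets out from 16 and comes back at 18. Asymmetric nucleophilic epoxidation of the enone (9-amino-9-deoxyepiquinine trifluoroacetate salt or its quinidine-derived counterpart, aqueous H2O2, dioxane) gives epoxy ketone F8. SmI2 in THF/MeOH at −78 °C cleaves the C2–O bond to give 18.

Step 15. The most likely failure is a sluggish ene reaction of the cis-disubstituted alkene, with photobleaching or over-oxidation on prolonged irradiation. The fallback sets out from 24 and comes back at 28. SeO2/tBuOOH oxidises the allylic methylene C9 (ene reaction, then [2,3] shift) to alcohol F9. MnO2 gives the regioisomeric enone F10 with the carbonyl at C9. MeLi/CeCl3 adds to the ketone only, giving tertiary allylic alcohol F11, and pyridinium chlorochromate, C5H5NH[CrO3Cl], effects the oxidative 1,3-transposition to 28.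

## Further compounds

F1 | step 5 | (1R,2S,5R)-menthyl ester of the methanol adduct of 10: bicyclo[3.1.1]hept-2-ene with C5(OMe)(SePh) and C11(H)(CO2R) (C5 and C11 epimers of no consequence) | COC2([Se]c1ccccc1)[C@H]3C=CC[C@@H]2C3C(=O)O[C@@H]4C[C@H](C)CC[C@H]4C(C)C
F2 | step 5 | trimethylsilyl ketene acetal of F1 (C11=C(OSiMe3)O-menthyl) | COC2([Se]c1ccccc1)[C@H]3C=CC[C@@H]2C3=C(O[Si](C)(C)C)O[C@@H]4C[C@H](C)CC[C@H]4C(C)C
F3 | step 4 | 1-(phenylsulfanyl)tricyclo[4.1.0.0(2,7)]hept-3-ene (racemic; enantiomer leading to F4 drawn) | [C@H]12[C@@H]3C=CC[C@H]1[C@]23Sc4ccccc4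
F4 | step 4 | (1R,2S,5R)-menthyl 7-(phenylsulfanyl)tricyclo[4.1.0.0(2,7)]hept-3-ene-1-carboxylate (SPh on C5, ester on C11) | O=C(O[C@@H]1C[C@H](C)CC[C@H]1C(C)C)[C@]23[C@@H]4C=CC[C@H]2[C@]34Sc5ccccc5
F5 | step 4 | thio analogue of 13 (C5 SPh) | C1=CC(=O)C[C@]2(Sc3ccccc3)[C@H]4C=CC[C@@H]2[C@]41C(=O)O[C@@H]5C[C@H](C)CC[C@H]5C(C)C
F6 | step 3 | tricyclo[4.1.0.0(2,7)]hept-3-ene-1-carboxylic acid, enantiomer corresponding to 8 | OC(=O)[C@]12[C@@H]3C=CC[C@H]1[C@H]23
F7 | step 3 | 1-phenylethylammonium salt of F6 (hand of the amine not drawn) | CC([NH3+])c1ccccc1.[O-]C(=O)[C@]12[C@@H]3C=CC[C@H]1[C@H]23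
F8 | step 8 | C1–C2 epoxide of 16, oxygen on the face toward C6 | [C@H]16O[C@@H]6C(=O)C(C)(C)[C@@H]2[C@H]3C=CC[C@@H]2[C@]31C(=O)O[C@@H]4C[C@H](C)CC[C@H]4C(C)C
F9 | step 15 | C9 allylic alcohol of 24 (C7=C8 retained; OH on the face toward C5) | CC(C)(C)[Si](C)(C)O[C@@H]1C[C@@H](OC(=O)CC(C)C)C(C)(C)[C@@H]2[C@H]3C=C[C@@H](O)[C@@H]2[C@]31C
F10 | step 15 | regioisomeric bridge enone: C9=O, C7=C8 | CC(C)(C)[Si](C)(C)O[C@@H]1C[C@@H](OC(=O)CC(C)C)C(C)(C)[C@@H]2[C@H]3C=CC(=O)[C@@H]2[C@]31C
F11 | step 15 | tertiary allylic alcohol: C9(OH)(CH3), C7=C8 (methyl on the face toward C5) | CC(C)(C)[Si](C)(C)O[C@@H]1C[C@@H](OC(=O)CC(C)C)C(C)(C)[C@@H]2[C@H]3C=C[C@](C)(O)[C@@H]2[C@]31C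
A1 | alternative 1 | bicyclo[3.1.1]heptenone with C11 exocyclic methylene and a (E)-CMe2–CO–CH=CH–O-(4-methoxybenzyl) chain on C5 | COc1ccc(cc1)CO/C=C/C(=O)C(C)(C)[C@@H]2[C@H]3C(=O)C=C(C)[C@@H]2C3=C
A2 | alternative 1 | tricyclic enone with C3 ketone and C1 4-methoxybenzyl ether | COc1ccc(cc1)CO[C@@H]2CC(=O)C(C)(C)[C@@H]3[C@H]4C(=O)C=C(C)[C@@H]3[C@]42C
A3 | alternative 2 | tert-butyl 1-methyl-3-oxocyclobutane-1-carboxylate | CC1(CC(=O)C1)C(=O)OC(C)(C)C
A4 | alternative 2 | (S)-2-(methoxymethyl)pyrrolidine | COC[C@@H]1CCCN1
A5 | alternative 2 | (Z)-3-chlorobut-2-enoyl chloride | C/C(Cl)=C/C(Cl)=O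
A6 | alternative 2 | tert-butyl 4,6-dimethyl-2,7-dioxobicyclo[3.1.1]hept-3-ene-6-carboxylate | CC(C)(C)OC(=O)[C@@]1(C)[C@@H]2C(=O)C=C(C)[C@H]1C2=O
A7 | alternative 3 | bicyclo[4.1.1]octane aldehyde: C6 formyl (epimerising), C10 isopropenyl, C11 methyl, O1 silyl ether, O3 isovalerate | CC(C)(C)[Si](C)(C)O[C@@H]1C[C@@H](OC(=O)CC(C)C)C(C)(C)[C@@H]2C(C=O)[C@@]1(C)[C@H]2C(C)=C
A8 | alternative 3 | tricyclic homoallylic alcohol with C7 hydroxyl and exocyclic methylene on C9 | CC(C)(C)[Si](C)(C)O[C@@H]1C[C@@H](OC(=O)CC(C)C)C(C)(C)[C@@H]2[C@H]3[C@H](O)CC(=C)[C@@H]2[C@]31C
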